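The numbers of this flask stand for no real mixture, and the outcome is calculated.

A small charge of partner, slightly below the starting material, goes into each of the three flasks, and I follow one partner molecule to see where it ends.

common to all: time 5.0 h
- dawn: starting material 20 mM; partner 19.0 mM; everything together at the start
- spring: starting material 20 mM; partner 19.0 mM (fed, over 1.0 h); all else is in the flask from the start; the feed brings no volume worth counting
- noon: starting material 20 mM (fed, over 1.0 h); partner 19.0 mM; all else is in the flask from the start; the feed brings no volume worth counting

    partner + intermediate C → side product (k1 = 6.21 M⁻¹ min⁻¹)
    starting material + partner → intermediate B (k2 = 10.5 M⁻¹ min⁻¹)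
    intermediate B → intermediate C (k3 = 0.0287 min⁻¹)
    partner + intermediate A → target (k4 = 3.26 M⁻¹ min⁻¹)
    starting material + partner → intermediate A (k5 = 2.10 M⁻¹ min⁻¹)
    crystals ⇌ target, rate k6*(cs6 - [target]) while solid is left; crystals form when [target] > cs6 (cs6 = 3.0 mM, k6 = 1.47 min⁻¹)

- amounts and yields of target count crystals too
- given per volume of solution although it is solid: crystals
- run time (dawn): 5.0 h

* the flask that comes out highest in share of target in target plus side product, or "all alike" when all lie within 1.5 percentage points (dawn / spring / noon / all alike)
* share of target in target plus side product at the end, dawn
* share of target in target plus side product at the end, spring
* share of target in target plus side product at the end, noon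

In dawn, partner is the limiting reagent, and its curve opens at a slope of 4.79 mM min⁻¹. Each starting material molecule that reacts forks: 16.7% becomes intermediate A and the rest becomes intermediate B. Intermediate B has a lifetime of 34.8 min, so early on c(intermediate C) grows as k3 times the time integral of c(intermediate B), while c(intermediate B)/c(intermediate A) stays at k2/k5. Surviving partner then forks again, between k4·c(intermediate A) and k1·c(intermediate C). The constants of these two arms combine into a balance time, the product k4·k5 over the product k1·k2·k3, 3.66 min, and in this estimate the charges cancel; it is a yardstick, not the moment at which the two arms are equal.

Starting material starts at 20 mM and cannot fall below 1.00 mM, the floor set by the partner charge; the second steps also take partner, so its end lies above this floor by an amount I do not reckon. Halfway between charge and floor gives a rough mean of 10.5 mM, and so a rough partner lifetime of 7.56 min. The knee of its curve lies about there, later than the balance time. Integrating both arms, with c(intermediate A) and c(intermediate B) rising as partner is spent and partner dying away with this lifetime, gives side product over target as lifetime over balance time. Both curves then level off, and the share of target is balance time over the sum of the two, 32.6% for dawn. In spring and noon the feed lasts 60 min, far beyond the balance time, so I expect lower shares there and pick dawn, but I reckon those two no further.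

The forecast also says dawn, with 30%, 19% and 25%, on the ground that “partner runs out before much of intermediate B has turned into C”. Its dawn figure lies below mine.

The flask gives dawn as highest, with 31.2%, 19.4% and 25.6%. In dawn, partner stands at 0% of its charge after 5.00 h, and the share after 50.0 h reads 31.2%. Through the balance time, the dawn share reads as a partner lifetime of 8.07 min. A neighbour of dawn holds 34 mM of starting material, so its mean is 24.5 mM, its lifetime 3.24 min, and its reckoned share 53.0%; that flask comes out at 50.5%.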